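**Retrosynthetic overview**
1. Target 15 ⇐ 14 by O-debenzylation; both acetates are carried from the start.
2. Key step: the dihydrofuran ring (the only ring made; both benzene rings are bought) closes by a formal [4+1] annulation. An o-quinone methide supplies electrophilic C3, and a chiral benzylic sulfonium ylide supplies C2, the vanillin carbinol carbon used here as a nucleophile. The C2–C3 bond forms first, then O1–C2 with loss of the sulfide; both stereocentres are set in this step.
3. o-Quinone methide precursor 7 ⇐ ortho-hydroxyalkylation of dihydroconiferyl acetate 2 with acetoxyacetaldehyde (C3a–C3 bond), then sulfinate exchange.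
4. Ylide precursor 10 ⇐ O-benzylvanillyl alcohol 8 + isothiocineole 9.

Assumption: the ylide of the (R)-limonene-derived isothiocineole is taken to react by the usual model (aryl syn to the sulfur lone pair, approach anti to the CMe2 bridge), which I derived by hand and could not check against data; if the sense is reversed, the (S)-limonene-derived sulfide is used instead.

**Route**

Step 1
Reactants: 1 dihydroconiferyl alcohol [4-(3-hydroxypropyl)-2-methoxyphenol]
Product: 2 3-(4-hydroxy-3-methoxyphenyl)propyl acetate
Conditions: vinyl acetate (3 equiv), Novozym 435 (CAL-B), MTBE, 40 °C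
Reagents that add atoms: vinyl acetate, C=COC(C)=O
Why: Lipase-catalysed irreversible transesterification (enzymatic chemoselective O-acylation) acetylates the primary alcohol and leaves the phenol free; no stereocentre is involved.

Step 2
Reactants: 2 3-(4-hydroxy-3-methoxyphenyl)propyl acetate; 3 2-oxoethyl acetate (acetoxyacetaldehyde); 4 phenylboronic acid
Product: 6 2-[5-(3-acetoxypropyl)-2-hydroxy-3-methoxyphenyl]-2-hydroxyethyl acetate (racemic), via benzodioxaborin 5 (not isolated)
Conditions: PhB(OH)2 (1.1 equiv), EtCO2H (0.3 equiv), toluene, reflux, Dean–Stark; then 30% H2O2, THF, 0 °C → rt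
Reagents that add atoms: none
Why: Nagata-type boronic-acid-templated ortho-hydroxyalkylation: the aryl boronate delivers the aldehyde to the only free ortho position through a six-membered transition state to give 5, and oxidative deboronation frees the diol; the new carbinol centre is racemic and is erased in step 5.

Step 3
Reactants: 6 2-[5-(3-acetoxypropyl)-2-hydroxy-3-methoxyphenyl]-2-hydroxyethyl acetate
Product: 7 2-[5-(3-acetoxypropyl)-2-hydroxy-3-methoxyphenyl]-2-(4-methylbenzenesulfonyl)ethyl acetate (racemic)
Conditions: p-TolSO2H (1.5 equiv), TsOH·H2O (10 mol %), MgSO4, CH2Cl2, rt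
Reagents that add atoms: p-toluenesulfinic acid, Cc1ccc(S(=O)O)cc1
Why: Acid-promoted substitution of an o-hydroxybenzylic alcohol by sulfinate (through the o-quinone methide/benzylic cation, assisted by the phenol and the neighbouring acetate) is the standard preparation of 2-(1-tosylalkyl)phenols; the centre stays racemic.

Step 4
Reactants: 8 4-(benzyloxy)-3-methoxybenzyl alcohol; 9 (1R,4R,5R)-isothiocineole [(1R,4R,5R)-4,7,7-trimethyl-6-thiabicyclo[3.2.1]octane, from (R)-limonene]
Product: 10 (1R,4R,5R,6R)-6-[4-(benzyloxy)-3-methoxybenzyl]-4,7,7-trimethyl-6-thiabicyclo[3.2.1]octan-6-ium tetrafluoroborate (S-benzyl exo)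
Conditions: HBF4·OEt2 (1.05 equiv), 9 (1.5 equiv), CH2Cl2, 0 °C → rt; precipitate with Et2O
Reagents that add atoms: tetrafluoroboric acid (diethyl ether complex), [H+].F[B-](F)(F)F
Why: SN1 S-alkylation of the sulfide by the electron-rich benzylic cation (alcohol/HBF4 sulfonium salt synthesis); alkylation on the exo lone pair, anti to the three-carbon bridge, gives a single sulfonium diastereomer.

Step 5
Reactants: 7 2-[5-(3-acetoxypropyl)-2-hydroxy-3-methoxyphenyl]-2-(4-methylbenzenesulfonyl)ethyl acetate; 10 the isothiocineolium tetrafluoroborate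
Product: 14 [(2S,3R)-5-(3-acetoxypropyl)-2-[4-(benzyloxy)-3-methoxyphenyl]-7-methoxy-2,3-dihydro-1-benzofuran-3-yl]methyl acetate, via sulfonium ylide 11 (not isolated), via o-quinone methide 12 (not isolated), via betaine 13 (not isolated)
Conditions: 10 (1.2 equiv), KHMDS (2.2 equiv), THF, −78 → −20 °C (potassium phenoxide of 7 added slowly to the pre-formed ylide)
Reagents that add atoms: none
Why: Proposed new method: KHMDS converts 10 into the semi-stabilised ylide 11, in which the carbon that will carry the ring oxygen reacts as a nucleophile, and converts 7 into o-quinone methide 12 by 1,4-elimination of sulfinate; aromatisation-driven conjugate addition joins these two normally electrophilic carbons (C2–C3) to give anti-betaine 13, whose phenoxide displaces the sulfide in a 5-exo-tet SN2 with inversion at C2; C2 (S) is set by the sulfide-controlled ylide face and C3 (R) by the anti, trans-selective addition (any cis isomer is removed by chromatography); the closest known reactions are the formal [4+1] annulation of o-quinone methides with sulfur ylides and the isothiocineole-mediated Corey–Chaykovsky epoxidation.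

Step 6
Reactants: 14 the benzyl ether from step 5
Product: 15 [(2S,3R)-5-(3-acetoxypropyl)-2-(4-hydroxy-3-methoxyphenyl)-7-methoxy-2,3-dihydro-1-benzofuran-3-yl]methyl acetate (CNP0227018.1)
Conditions: H2 (1 atm), 10% Pd/C, EtOAc, rt, stopped after 1 equiv H2
Reagents that add atoms: none
Why: Catalytic hydrogenolysis of the phenolic benzyl ether (O-debenzylation) under neutral conditions leaves both acetates and both stereocentres untouched; stopping after one equivalent of hydrogen spares the ring C2–O bond.

**Compound list**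
1 | dihydroconiferyl alcohol, 4-(3-hydroxypropyl)-2-methoxyphenol | COc1cc(CCCO)ccc1O | starting material
2 | 3-(4-hydroxy-3-methoxyphenyl)propyl acetate | COc1cc(CCCOC(C)=O)ccc1O | intermediate
3 | 2-oxoethyl acetate (acetoxyacetaldehyde) | CC(=O)OCC=O | starting material
4 | phenylboronic acid | OB(O)c1ccccc1 | starting material
5 | [6-(3-acetoxypropyl)-8-methoxy-2-phenyl-4H-1,3,2-benzodioxaborin-4-yl]methyl acetate (racemic) | COc1cc(CCCOC(C)=O)cc2c1OB(c1ccccc1)OC2COC(C)=O | intermediate
6 | 2-[5-(3-acetoxypropyl)-2-hydroxy-3-methoxyphenyl]-2-hydroxyethyl acetate (racemic) | COc1cc(CCCOC(C)=O)cc(C(O)COC(C)=O)c1O | intermediate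
7 | 2-[5-(3-acetoxypropyl)-2-hydroxy-3-methoxyphenyl]-2-(4-methylbenzenesulfonyl)ethyl acetate (racemic) | COc1cc(CCCOC(C)=O)cc(C(COC(C)=O)S(=O)(=O)c2ccc(C)cc2)c1O | intermediate
8 | 4-(benzyloxy)-3-methoxybenzyl alcohol | COc1cc(CO)ccc1OCc1ccccc1 | starting material
9 | (1R,4R,5R)-isothiocineole | C[C@@H]1CC[C@@H]2C[C@H]1SC2(C)C | starting material
10 | (1R,4R,5R,6R)-6-[4-(benzyloxy)-3-methoxybenzyl]-4,7,7-trimethyl-6-thiabicyclo[3.2.1]octan-6-ium tetrafluoroborate | C[C@@H]1CC[C@@H]2C[C@H]1[S@@+](Cc1ccc(OCc3ccccc3)c(OC)c1)C2(C)C.F[B-](F)(F)F | intermediate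
11 | sulfonium ylide of 10 (benzylic methanide on sulfur) | C[C@@H]1CC[C@@H]2C[C@H]1[S@@+]([CH-]c1ccc(OCc3ccccc3)c(OC)c1)C2(C)C | intermediate
12 | (6E)-6-(2-acetoxyethylidene)-4-(3-acetoxypropyl)-2-methoxycyclohexa-2,4-dien-1-one (o-quinone methide) | COC1=CC(CCCOC(C)=O)=C/C(=C\COC(C)=O)C1=O | intermediate
13 | anti-betaine from 11 + 12: phenoxide with the sulfonium on the future C2 (C2 R, C3 R, benzofuran numbering) | [O-]c1c(OC)cc(CCCOC(C)=O)cc1[C@H](COC(C)=O)[C@H](c1ccc(OCc2ccccc2)c(OC)c1)[S@@+]1[C@@H]2C[C@@H](CC[C@H]2C)C1(C)C | intermediate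
14 | [(2S,3R)-5-(3-acetoxypropyl)-2-[4-(benzyloxy)-3-methoxyphenyl]-7-methoxy-2,3-dihydro-1-benzofuran-3-yl]methyl acetate | COc1cc([C@H]2Oc3c(OC)cc(CCCOC(C)=O)cc3[C@@H]2COC(C)=O)ccc1OCc1ccccc1 | intermediate
15 | [(2S,3R)-5-(3-acetoxypropyl)-2-(4-hydroxy-3-methoxyphenyl)-7-methoxy-2,3-dihydro-1-benzofuran-3-yl]methyl acetate | COc1cc([C@H]2Oc3c(OC)cc(CCCOC(C)=O)cc3[C@@H]2COC(C)=O)ccc1O | target

**Totals**
Total steps: 6. Longest linear sequence: 5 (steps 1, 2, 3, 5, 6); step 4 is the convergent branch.

**Three steps most likely to fail**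

Step 5 (key annulation). The alkyl-substituted o-quinone methide 12 can tautomerise to the o-hydroxystyrene enol acetate or oligomerise before the hindered chiral ylide adds. An SN1-type ring closure of the electron-rich benzylic sulfonium could also erode the ee. The fallback sets out from 7 and 8 and comes back at 14; it gives up reagent control and uses a racemic annulation followed by resolution. Alcohol 8 is S-alkylated onto tetrahydrothiophene (HBF4·OEt2, CH2Cl2) to give the unhindered achiral salt 1-[4-(benzyloxy)-3-methoxybenzyl]tetrahydrothiophenium tetrafluoroborate F1. Its ylide (Cs2CO3, MeCN, 0 °C) traps the quinone methide from 7 faster than the isothiocineole ylide and gives racemic trans-[5-(3-acetoxypropyl)-2-[4-(benzyloxy)-3-methoxyphenyl]-7-methoxy-2,3-dihydro-1-benzofuran-3-yl]methyl acetate F2. Preparative chiral SFC of F2 delivers the (2S,3R)-enantiomer 14.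

Step 3 (sulfone formation). The β-acetoxy group slows ionisation of the benzylic alcohol and can migrate under acid. The fallback sets out from 6 and comes back at the o-quinone methide 12 inside step 5; it replaces cation chemistry by acylation, with acetate as the leaving group. Diol 6 is peracetylated (Ac2O, pyridine, DMAP) to 1-[2-acetoxy-5-(3-acetoxypropyl)-3-methoxyphenyl]ethane-1,2-diyl diacetate F3. The aryl acetate alone is removed with hydrazine acetate (DMF, 0 °C) to give 1-[5-(3-acetoxypropyl)-2-hydroxy-3-methoxyphenyl]ethane-1,2-diyl diacetate F4. Under the step 5 base the phenoxide of F4 expels acetate instead of sulfinate and gives the same 12.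

Step 2 (ortho-hydroxyalkylation). The α-acyloxy aldehyde may self-condense, and the ortho-methoxy group may disturb the boronate template. The fallback sets out from 2 and comes back at 6; it builds the C3a–C3 bond by acyl migration and reduction instead. Phenol 2 is O-acylated with acetoxyacetyl chloride (K2CO3, acetone) to 4-(3-acetoxypropyl)-2-methoxyphenyl 2-acetoxyacetate F5. Photo-Fries rearrangement (254 nm, cyclohexane; the para position is blocked, so only the free ortho position can accept the acyl group) gives 2-[5-(3-acetoxypropyl)-2-hydroxy-3-methoxyphenyl]-2-oxoethyl acetate F6. NaBH4 (MeOH/THF, −20 °C) reduces the ketone of F6 to diol 6.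

**Further compounds**
F1 | step 5 | 1-[4-(benzyloxy)-3-methoxybenzyl]tetrahydrothiophenium tetrafluoroborate | COc1cc(C[S+]2CCCC2)ccc1OCc1ccccc1.F[B-](F)(F)F
F2 | step 5 | racemic trans-[5-(3-acetoxypropyl)-2-[4-(benzyloxy)-3-methoxyphenyl]-7-methoxy-2,3-dihydro-1-benzofuran-3-yl]methyl acetate (relative configuration shown) | COc1cc([C@H]2Oc3c(OC)cc(CCCOC(C)=O)cc3[C@@H]2COC(C)=O)ccc1OCc1ccccc1
F3 | step 3 | 1-[2-acetoxy-5-(3-acetoxypropyl)-3-methoxyphenyl]ethane-1,2-diyl diacetate (racemic) | COc1cc(CCCOC(C)=O)cc(C(OC(C)=O)COC(C)=O)c1OC(C)=O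
F4 | step 3 | 1-[5-(3-acetoxypropyl)-2-hydroxy-3-methoxyphenyl]ethane-1,2-diyl diacetate (racemic) | COc1cc(CCCOC(C)=O)cc(C(OC(C)=O)COC(C)=O)c1O
F5 | step 2 | 4-(3-acetoxypropyl)-2-methoxyphenyl 2-acetoxyacetate | COc1cc(CCCOC(C)=O)ccc1OC(=O)COC(C)=O
F6 | step 2 | 2-[5-(3-acetoxypropyl)-2-hydroxy-3-methoxyphenyl]-2-oxoethyl acetate | COc1cc(CCCOC(C)=O)cc(C(=O)COC(C)=O)c1O
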